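I decided to read this flask off the west run instead of fitting anything, since west carries the same charges of free catalyst and coupling partner.

| flask | substrate | coupling partner | free catalyst | remark |
|---|---|---|---|---|
| west | 1 M | 2.4 M | 1.3 mM | run made earlier |
| south | 2 M | 2.4 M | 2 mM | run made earlier |
| flask | 2.0 M | 2.40 M | 1.3 mM |  |

| run | time / min | target / % | substrate / % |
|---|---|---|---|
| west | 5.00 | 19 | 83 |
| west | 10.0 | 33 | 66 |
| west | 15.0 | 47 | 52 |
| west | 20.0 | 58 | 41 |
| west | 25.0 | 67 | 34 |
| south | 2.00 | 5 | 93 |
| south | 4.00 | 13 | 87 |
| south | 6.00 | 17 | 83 |
| south | 12.0 | 34 | 68 |
| south | 25.0 | 48 | 51 |

(readings scatter by 1.5 percentage points)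

- the numbers in the tables scatter with a standard deviation of 1.5 percentage points
- what may be going on: substrate + free catalyst -> catalyst intermediate A; 2 coupling partner -> self-condensation product; coupling partner + catalyst intermediate A <-> catalyst intermediate B; catalyst intermediate B -> free catalyst + target
- no earlier run changes the charge of coupling partner; that part of a forecast is a guess

- apparent order in coupling partner when 30 % of the substrate are converted (percent change of the rate of making target for one percent more coupling partner charged)
- factor on the rate of making target when 30 % of the substrate are converted if free catalyst is charged twice over

Substrate turns free catalyst into catalyst intermediate A, coupling partner joins that reversibly to give catalyst intermediate B, and catalyst intermediate B releases target and free catalyst. Coupling partner also condenses with itself, and no earlier run varies its charge, so that part stays a guess.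

Target leaves from catalyst intermediate B, so the turnover, the rate of making target per catalyst charged, is the rate constant of that last step times the share of catalyst standing as catalyst intermediate B. Early turnover is 29.2 min⁻¹ in west and 32.5 min⁻¹ in south, a gap far smaller than the factor 2.00 on substrate, so I let this flask follow west. Its 30 % conversion means 0.600 M made, which west passes between 15.0 min and 25.0 min, and there the turnover is 15.4 min⁻¹.

Two colleagues dispute what this means for the order. The first holds that catalyst intermediate A is the resting state, so the rate follows c(coupling partner) and the turnover ratio 0.526 puts about 1.26 M of coupling partner in the flask at that point. Extra charge then counts for more than its own percent. The second holds that the early turnover is already the ceiling, which makes 0.526 the share standing as catalyst intermediate B, and the first view's order shrinks to the remaining 0.474 of itself. I commit to a multiplier between those two, below one.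

The forecast says 1.35 and 2.7, with “catalyst resting before the coupling step”.

The simulation gives 0.94 and 2.82.

    substrate + free catalyst → catalyst intermediate A (k = 490 M⁻¹ min⁻¹)
    2 coupling partner → self-condensation product (k = 0.0150 M⁻¹ min⁻¹)
    coupling partner + catalyst intermediate A ⇌ catalyst intermediate B (K = 21.0 M⁻¹, k = 29.0 M⁻¹ min⁻¹)
    catalyst intermediate B → free catalyst + target (k = 72.0 min⁻¹)

Catalyst intermediate B stands at 25.2 % of the catalyst after 15.0 min and 14.3 % after 30.0 min, while the flask reaches 30 % conversion at 20.2 min. The turnover 15.4 min⁻¹ divided by 72 min⁻¹ gives a share of 21.4 %, so the multiplier is 0.786, above the second view's 0.474. The first view's waiting catalyst stands there on both sides of that moment: in this flask catalyst intermediate A holds 72.3 % after 15.0 min, more than catalyst intermediate B, and 84.0 % after 30.0 min.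

The data stem from a simulated flask on assumed constants.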